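## The problem

Numbering used throughout (longipinane numbering): C1 is the ketone carbon, C2 the =CH, C3 the alkene carbon carrying methyl C12; C4, C5, C11 and C10 form the cyclobutane; C6 carries the geminal methyls C13 and C14; C7 carries the 3-methylbut-2-enoate (senecioate); C8 is CH2; C9 carries the (E)-2-methylbut-2-enoate (tiglate); C10 is quaternary and carries methyl C15. The target is (4R,5S,7R,9R,10R,11R).

The core is a cyclobutane with both diagonals bridged: C4/C11 by the enone unit C3=C2–C1(=O), giving a bicyclo[3.1.1]hept-3-en-2-one, and C5/C10 by C6–C7–C8–C9, giving a bicyclo[4.1.1]octane. Four of the six stereocentres sit on the four-membered ring, one of them the quaternary C10. The two bridges lock their relative configuration, so the open questions are their absolute sense and their relation to C7 and C9. C7 and C9 are a 1,3-anti diol, both neopentyl, carrying two different unsaturated esters that must be told apart. C5 and C10 cannot be epimerised, and C11 is a bridgehead α to the ketone, so nothing on the cyclobutane can be corrected after the ring is made. Sensitive features are the strained ring (cationic rearrangement, opening of any radical or cation at C3), the light-sensitive enone, E/Z isomerisation of the tiglate, deconjugation of the senecioate, and β-elimination of any β-acyloxy ketone.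

The feature that makes the key step possible: the fifteen skeletal carbons form one unbranched, head-to-tail isoprenoid chain C5–C4–C3(C12)–C2–C1–C11–C10(C15)–C9–C8–C7–C6(C13,C14). The cyclobutane arises from only two extra bonds, C5–C11 and C4–C10. These are exactly the bonds a ketene C4=C5=O forms with a C10=C11 alkene held three atoms away (C3, C2, C1). The ketene carbonyl carbon then lands on C5, the one cyclobutane carbon that must still be joined to C6 to close the seven-membered ring.

## Retrosynthesis

**Enone and senecioate (27 ⇒ 25 ⇒ 24 ⇒ 22 + 23).** The C1 ketone and C2=C3 alkene are traced to a C1 carbinol with an exocyclic C3=C12 alkene (25): oxidation gives the deconjugated enone 26, which conjugates to 27. This keeps the photolabile enone out of all earlier steps. The C7 ester is cut to alcohol 22 and 3-methylbut-2-enoic acid 23.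

**Tiglate and C7 stereocentre (22 ⇒ 20 + 21).** The O9–acyl bond and the C7–H bond are cut together. β-Hydroxy ketone 20 and (E)-2-methylbut-2-enal 21 give 22 in an Evans–Tishchenko reaction. Against separate reduction and two acylations, this one operation reduces C7 anti to O-9, installs the tiglate on O-9 and leaves only O-7 free, so the two similar hydroxyls are never in competition. The forward step needs intramolecular hydride delivery on the face of O-9.

**Seven-membered ring (20 ⇐ 19 ⇐ 18 ⇐ 17 ⇐ 15).** The C5–C6 bond is cut. In 15, C5 is a cyclobutanone carbonyl and C6 the α-carbon of an isopropenyl ketone; conjugate reduction generates the C6 enolate regiospecifically and the strained ketone accepts it. Closing at C7–C8 or C8–C9 instead would require making the C5–C6 bond intermolecularly between two fully substituted carbons, with a facial problem at C5. Closing at C5 makes C5 a bridgehead, so its configuration is dictated. The price is one oxygen on C5, removed through oxalate 18.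

**Cyclobutane and six-membered ring (15 ⇐ 12, key).** C5–C11 and C4–C10 are cut together. Acid 12 is an acyclic farnesoate-type chain with two stereocentres; the product is bicyclic with three new stereocentres including quaternary C10. The forward reaction is a thermal intramolecular vinylketene–alkene [2+2] cycloaddition. It must be crossed (bridged), stereospecific in the alkene, and face-selective.

**Chain (12 ⇐ 11 ⇐ 10 ⇐ 7 + 9; 7 ⇐ 5 ⇐ 4 ⇐ 2 + 3).** C8–C9 is cut to enal 7 and enol silane 9 (from 8) by a catalytic asymmetric Mukaiyama aldol, which sets C9. The aldehyde of 7 comes from allylic oxidation of the (E)-methyl of 5. The C1–C2 bond of 4 comes from a catalytic asymmetric vinylogous Mukaiyama aldol of dienolate 2 (from 1) with 3-methylbut-2-enal 3, which sets C1. All five building blocks (1, 3, 8, 21, 23) are commercial C5 compounds.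

## Roads not taken

Alternative 1: The most obvious cut is the biomimetic one, C4–C10 and C5–C11 as a photochemical [2+2] of two alkenes (C4=C5 and C10=C11) inside the eleven-membered trienone A1. The forward step is irradiation of A1 above 300 nm. The chosen plan is better for three reasons. A1 is a medium ring with three defined alkenes (one Z inside a cross-conjugated dienone) and two stereocentres, so the precursor is no easier than the target. The enone triplet reacts through 1,4-biradicals, so alkene geometry is not transmitted to C10, and with three atoms between the alkenes the first bond prefers five-membered-ring formation (C11–C4), which leads to the parallel, not the crossed, mode. The product chromophore absorbs the same light and can undergo a 1,3-shift. The ketene route makes the same two bonds thermally and stereospecifically from an open chain.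

Alternative 2: Cut only C5–C11 and close it by intramolecular enolate alkylation of the bicyclo[5.4.0] keto tosylate A2 (α′-enolate at C11 with KN(SiMe3)2, displacement at C5). The chosen plan is better because C5 is a secondary neopentyl carbon next to quaternary C6, so SN2 closure of a four-membered ring there should be very slow. Elimination, fragmentation and γ-deprotonation of the enone would compete. A2 already carries five stereocentres on two rings, so the key step would add one bond to a precursor as hard as the target.

Alternative 3: Cut C5–C6 and C9–C10 and add the four-carbon bridge across the central bond of bicyclo[1.1.0]butane A3 with the 1-methoxy-3-siloxy diene A4 in a formal (4+3) cycloaddition. The chosen plan is better because such strain-release cycloadditions rely on an acyl or aryl group on a bridgehead to polarise the central bond, and A3 has only H and CH3 there. Both new bonds would end at quaternary carbons, the orientation of A4 and the C9 configuration are uncontrolled, and C7 would still need a stereoselective reduction. Two bonds would rest on chemistry without precedent, where the chosen route uses known reaction types only.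

Key step: step 9

**Assumptions (remarks on the chemistry)**

- The chlorosilyl cation complex of the (R,R)-bisphosphoramide C51H52N6O2P2 is taken to deliver carbon nucleophiles to the Re face of conjugated aldehydes. This catalyst consists of two N,N'-dimethyl-1,1'-binaphthyl-2,2'-diamine phosphoric triamide units joined through their N-methyl nitrogens by a pentane-1,5-diyl chain. If the sense is opposite, the two antipodes are exchanged between steps 2 and 6 and nothing else changes.
- Dehydrochlorination of 13 is taken to occur through the C12 methyl hydrogen, giving the exocyclic alkene shown. If a C2 hydrogen is lost instead, the alkene ends inside the ring and the material still converges at step 17.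

## Route

Step 1
Reactants: 1 methyl 3-methylbut-2-enoate
Product: 2 (1Z)-1-(tert-butyldimethylsilyloxy)-1-methoxy-3-methylbuta-1,3-diene
Conditions: LiN(i-Pr)2, THF, −78 °C; TBSCl, DMPU, −78 °C to rt; distil
Reagents that add atoms: tert-butyldimethylsilyl chloride, CC(C)(C)[Si](C)(C)Cl
Why: Kinetic γ-deprotonation of the enoate and O-silylation of the dienolate (silyl ketene acetal formation); the ketene acetal geometry has no bearing on step 2.

Step 2
Reactants: 2 (1Z)-1-(tert-butyldimethylsilyloxy)-1-methoxy-3-methylbuta-1,3-diene; 3 3-methylbut-2-enal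
Product: 4 methyl (2E,5S)-5-hydroxy-3,7-dimethylocta-2,6-dienoate
Conditions: SiCl4 (1.1 equiv), (S,S)-bisphosphoramide C51H52N6O2P2 (2 mol %), i-Pr2NEt (10 mol %), CH2Cl2, −78 °C; aq. NaHCO3
Reagents that add atoms: none
Why: Lewis-base-catalysed, SiCl4-mediated vinylogous Mukaiyama aldol addition; the chiral silyl cation binds the enal and exposes its Si face to the unhindered γ-CH2 of the dienolate, which sets the carbinol centre (C1 of the target) as S.

Step 3
Reactants: 4 methyl (2E,5S)-5-hydroxy-3,7-dimethylocta-2,6-dienoate
Product: 5 methyl (2E,5S)-5-(tert-butyldimethylsilyloxy)-3,7-dimethylocta-2,6-dienoate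
Conditions: TBSCl, imidazole, DMF, rt
Reagents that add atoms: tert-butyldimethylsilyl chloride, CC(C)(C)[Si](C)(C)Cl
Why: Standard silylation of a secondary allylic alcohol; TBS is chosen to survive the acidic selenium step and every step up to step 16.

Step 4
Reactants: 5 methyl (2E,5S)-5-(tert-butyldimethylsilyloxy)-3,7-dimethylocta-2,6-dienoate
Product: 7 methyl (2E,5S,6E)-5-(tert-butyldimethylsilyloxy)-3,7-dimethyl-8-oxoocta-2,6-dienoate, via allylic alcohol 6 (not isolated)
Conditions: SeO2 (0.3 equiv), t-BuOOH (decane), CH2Cl2, 0 °C to rt; then MnO2, CH2Cl2, rt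
Reagents that add atoms: selenium dioxide, O=[Se]=O; tert-butyl hydroperoxide, CC(C)(C)OO
Why: Riley allylic oxidation (ene reaction, then [2,3]-shift) attacks the electron-rich trisubstituted alkene at its (E)-methyl group, so the new carbonyl carbon ends trans to the chain; the enoate alkene is too electron-poor to react, and MnO2 converts co-formed alcohol 6 into 7.

Step 5
Reactants: 8 3-methylbut-3-en-2-one
Product: 9 3-methyl-2-(trimethylsilyloxy)buta-1,3-diene
Conditions: LiN(i-Pr)2, THF, −78 °C; TMSCl; distil
Reagents that add atoms: chlorotrimethylsilane, C[Si](C)(C)Cl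
Why: The acetyl methyl is the only enolisable position, so kinetic enolisation and O-silylation give a single enol silane.

Step 6
Reactants: 7 methyl (2E,5S,6E)-5-(tert-butyldimethylsilyloxy)-3,7-dimethyl-8-oxoocta-2,6-dienoate; 9 3-methyl-2-(trimethylsilyloxy)buta-1,3-diene
Product: 10 methyl (2E,5S,6E,8R)-5-(tert-butyldimethylsilyloxy)-8-hydroxy-3,7,11-trimethyl-10-oxododeca-2,6,11-trienoate
Conditions: SiCl4 (1.5 equiv), (R,R)-bisphosphoramide C51H52N6O2P2 (5 mol %), i-Pr2NEt (10 mol %), CH2Cl2, −78 °C; aq. NaHCO3
Reagents that add atoms: none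
Why: Lewis-base-catalysed Mukaiyama aldol addition of a methyl ketone enol silane to a conjugated aldehyde; the catalyst directs attack to the Re face, giving 8R (C9 of the target), and the existing centre is five atoms away and should not interfere.

Step 7
Reactants: 10 methyl (2E,5S,6E,8R)-5-(tert-butyldimethylsilyloxy)-8-hydroxy-3,7,11-trimethyl-10-oxododeca-2,6,11-trienoate
Product: 11 methyl (2E,5S,6E,8R)-5-(tert-butyldimethylsilyloxy)-3,7,11-trimethyl-10-oxo-8-(triethylsilyloxy)dodeca-2,6,11-trienoate
Conditions: TESCl, imidazole, DMAP (cat.), DMF, 0 °C to rt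
Reagents that add atoms: chlorotriethylsilane, CC[Si](CC)(CC)Cl
Why: Silylation of the β-hydroxy ketone blocks retro-aldol and ketene trapping; TES is chosen so that it can later be removed in the presence of the secondary TBS ether.

Step 8
Reactants: 11 methyl (2E,5S,6E,8R)-5-(tert-butyldimethylsilyloxy)-3,7,11-trimethyl-10-oxo-8-(triethylsilyloxy)dodeca-2,6,11-trienoate
Product: 12 (2E,5S,6E,8R)-5-(tert-butyldimethylsilyloxy)-3,7,11-trimethyl-10-oxo-8-(triethylsilyloxy)dodeca-2,6,11-trienoic acid
Conditions: Me3SnOH, 1,2-dichloroethane, 80 °C; aq. KHSO4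
Reagents that add atoms: trimethyltin hydroxide, C[Sn](C)(C)O
Why: Tin-hydroxide cleavage of a methyl ester under near-neutral conditions, so the β-silyloxy ketone does not eliminate and the 1,1-disubstituted enone is not attacked.

Step 9
Reactants: 12 (2E,5S,6E,8R)-5-(tert-butyldimethylsilyloxy)-3,7,11-trimethyl-10-oxo-8-(triethylsilyloxy)dodeca-2,6,11-trienoic acid
Product: 15 (1R,4S,5R,7R)-4-(tert-butyldimethylsilyloxy)-7-methyl-2-methylidene-7-[(1R)-4-methyl-3-oxo-1-(triethylsilyloxy)pent-4-en-1-yl]bicyclo[3.1.1]heptan-6-one, via acyl chloride 13 (not isolated), via vinylketene 14 (not isolated)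
Conditions: 1-chloro-N,N,2-trimethylprop-1-en-1-amine (1.2 equiv), CH2Cl2, 0 °C to rt; then slow addition to Et3N (5 equiv), toluene, 110 °C, 0.005 M
Reagents that add atoms: none
Why: The chloroenamine converts 12 into acyl chloride 13 without acid, and Et3N then removes HCl across C5–C4–C3–C12 to give vinylketene 14, whose C4=C5 bond adds thermally across the C10=C11 alkene held by the three-atom tether C3–C2–C1. The closest known reaction type is the intramolecular vinylketene–alkene [2+2] cycloaddition of geranoyl- and farnesoyl-type chlorides to 2-methylidenebicyclo[3.1.1]heptan-6-ones. The four-membered ring closes by an asynchronous concerted [2+2]: the electrophilic ketene carbon C5 bonds first to the less substituted C11, and the developing tertiary cation at C10 collapses onto C4. The six-membered ring C4–C3–C2–C1–C11–C10 closes as a consequence of this crossed (bridged) mode, since the fused mode would place charge on secondary C11. C10 is set by the E geometry of the alkene: suprafacial addition keeps C15 cis to C1 (over the three-carbon bridge) and places C9 on the side of C5. C4 and C11 are fixed as a pair by the bridge, and their absolute sense comes from the C1 silyloxy centre: A(1,3) strain with the cis methyl C15 keeps the small hydrogen toward C15 and the OTBS group turned away, so the ketene is delivered to the face that leaves OTBS on the C5 side. The step needs crossed over fused closure (secured by the trisubstituted alkene), one alkene face (secured by C1) and intramolecular over intermolecular ketene capture (secured by high dilution; the isopropenyl ketone is out of reach). C1 ends as a ketone, so it serves purely as a removable controller.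

Step 10
Reactants: 15 (1R,4S,5R,7R)-4-(tert-butyldimethylsilyloxy)-7-methyl-2-methylidene-7-[(1R)-4-methyl-3-oxo-1-(triethylsilyloxy)pent-4-en-1-yl]bicyclo[3.1.1]heptan-6-one
Product: 17 (1S,4R,5R,9R,10R,11R)-1-(tert-butyldimethylsilyloxy)-5-hydroxy-9-(triethylsilyloxy)longipin-3(12)-en-7-one, via copper enolate 16 (not isolated)
Conditions: [(Ph3P)CuH]6 (0.35 equiv), toluene, −40 to 0 °C; aq. NH4Cl
Reagents that add atoms: none
Why: Reductive aldol cyclisation: conjugate hydride addition to the enone gives the fully substituted copper enolate 16 at C6 only, which adds (7-exo-trig) to the strained cyclobutanone carbonyl C5 and makes the C5–C6 bond between two fully substituted carbons. C5 becomes a bridgehead, so its configuration is dictated by the chain on the C9 face, and the former methylene becomes methyl C13/C14.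

Step 11
Reactants: 17 (1S,4R,5R,9R,10R,11R)-1-(tert-butyldimethylsilyloxy)-5-hydroxy-9-(triethylsilyloxy)longipin-3(12)-en-7-one
Product: 18 (1S,4R,5R,9R,10R,11R)-1-(tert-butyldimethylsilyloxy)-5-(methoxyoxalyloxy)-9-(triethylsilyloxy)longipin-3(12)-en-7-one
Conditions: ClC(O)CO2Me, DMAP, pyridine, CH2Cl2, 0 °C to rt
Reagents that add atoms: methyl chlorooxoacetate, COC(=O)C(=O)Cl
Why: O-Acylation of the tertiary bridgehead alcohol by a small, very reactive acyl chloride under non-ionising conditions, so no alkoxide forms and retro-aldol is avoided.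

Step 12
Reactants: 18 (1S,4R,5R,9R,10R,11R)-1-(tert-butyldimethylsilyloxy)-5-(methoxyoxalyloxy)-9-(triethylsilyloxy)longipin-3(12)-en-7-one
Product: 19 (1S,4R,5S,9R,10R,11R)-1-(tert-butyldimethylsilyloxy)-9-(triethylsilyloxy)longipin-3(12)-en-7-one
Conditions: Bu3SnH (3 equiv), AIBN (0.2 equiv), toluene, 100 °C
Reagents that add atoms: none
Why: Barton–McCombie-type radical deoxygenation of a tertiary methyl oxalate; the C5 radical is a bridgehead of the bicyclo[4.1.1] unit, so hydrogen transfer can only give the required C5–H.

Step 13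
Reactants: 19 (1S,4R,5S,9R,10R,11R)-1-(tert-butyldimethylsilyloxy)-9-(triethylsilyloxy)longipin-3(12)-en-7-one
Product: 20 (1S,4R,5S,9R,10R,11R)-1-(tert-butyldimethylsilyloxy)-9-hydroxylongipin-3(12)-en-7-one
Conditions: pyridinium p-toluenesulfonate, MeOH/CH2Cl2, 0 °C to rt
Reagents that add atoms: none
Why: Acid-catalysed methanolysis removes the TES ether much faster than the secondary TBS ether and frees the β-hydroxy ketone without base.

Step 14
Reactants: 20 (1S,4R,5S,9R,10R,11R)-1-(tert-butyldimethylsilyloxy)-9-hydroxylongipin-3(12)-en-7-one; 21 (E)-2-methylbut-2-enal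
Product: 22 (1S,4R,5S,7R,9R,10R,11R)-1-(tert-butyldimethylsilyloxy)-7-hydroxylongipin-3(12)-en-9-yl (E)-2-methylbut-2-enoate
Conditions: SmI2 (0.3 equiv, premixed with 21, 6 equiv), THF, −10 °C, dark
Reagents that add atoms: none
Why: Evans–Tishchenko reaction: the hemiacetal of O-9 with 21 and the C7 carbonyl are held on trivalent samarium, and the hemiacetal hydride shifts to C7 on the face of O-9. This gives the 1,3-anti relation (7R) and turns the aldehyde carbon into the tiglate on O-9.

Step 15
Reactants: 22 (1S,4R,5S,7R,9R,10R,11R)-1-(tert-butyldimethylsilyloxy)-7-hydroxylongipin-3(12)-en-9-yl (E)-2-methylbut-2-enoate; 23 3-methylbut-2-enoic acid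
Product: 24 (1S,4R,5S,7R,9R,10R,11R)-1-(tert-butyldimethylsilyloxy)-7-(3-methylbut-2-enoyloxy)longipin-3(12)-en-9-yl (E)-2-methylbut-2-enoate
Conditions: 2-methyl-6-nitrobenzoic anhydride (MNBA), DMAP, Et3N, CH2Cl2, rt to 40 °C
Reagents that add atoms: none
Why: Mixed-anhydride esterification suited to hindered secondary alcohols; it avoids the acyl chloride with amine base, which would deconjugate the senecioyl group through a vinylketene.

Step 16
Reactants: 24 (1S,4R,5S,7R,9R,10R,11R)-1-(tert-butyldimethylsilyloxy)-7-(3-methylbut-2-enoyloxy)longipin-3(12)-en-9-yl (E)-2-methylbut-2-enoate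
Product: 25 (1S,4R,5S,7R,9R,10R,11R)-1-hydroxy-7-(3-methylbut-2-enoyloxy)longipin-3(12)-en-9-yl (E)-2-methylbut-2-enoate
Conditions: HF·pyridine, pyridine, THF, 0 °C to rt
Reagents that add atoms: none
Why: Buffered fluoride cleavage of the secondary TBS ether; both esters and the alkene are inert to it.

Step 17
Reactants: 25 (1S,4R,5S,7R,9R,10R,11R)-1-hydroxy-7-(3-methylbut-2-enoyloxy)longipin-3(12)-en-9-yl (E)-2-methylbut-2-enoate
Product: 27 (4R,5S,7R,9R,10R,11R)-7-(3-methylbut-2-enoyloxy)-9-[(E)-2-methylbut-2-enoyloxy]longipin-2-en-1-one, via deconjugated enone 26 (not isolated)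
Conditions: DMP (1,1,1-triacetoxy-1,1-dihydro-1,2-benziodoxol-3(1H)-one), NaHCO3, CH2Cl2, 0 °C to rt; then DBU (0.2 equiv), 0 °C
Reagents that add atoms: none
Why: Periodinane oxidation of the C1 carbinol, then base-mediated conjugation through the dienolate (deprotonation at C2, protonation at C12) to the more stable endocyclic enone. C11 cannot epimerise because enolisation toward a bridgehead is geometrically excluded, and no β-acyloxy ketone remains.

## Compound list

1 | methyl 3-methylbut-2-enoate | COC(=O)C=C(C)C | starting material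
2 | (1Z)-1-(tert-butyldimethylsilyloxy)-1-methoxy-3-methylbuta-1,3-diene | CO/C(O[Si](C)(C)C(C)(C)C)=C/C(C)=C | intermediate
3 | 3-methylbut-2-enal | CC(C)=CC=O | starting material
4 | methyl (2E,5S)-5-hydroxy-3,7-dimethylocta-2,6-dienoate | COC(=O)/C=C(\C)C[C@H](O)C=C(C)C | intermediate
5 | methyl (2E,5S)-5-(tert-butyldimethylsilyloxy)-3,7-dimethylocta-2,6-dienoate | COC(=O)/C=C(\C)C[C@H](O[Si](C)(C)C(C)(C)C)C=C(C)C | intermediate
6 | methyl (2E,5S,6E)-5-(tert-butyldimethylsilyloxy)-8-hydroxy-3,7-dimethylocta-2,6-dienoate | COC(=O)/C=C(\C)C[C@H](O[Si](C)(C)C(C)(C)C)/C=C(\C)CO | intermediate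
7 | methyl (2E,5S,6E)-5-(tert-butyldimethylsilyloxy)-3,7-dimethyl-8-oxoocta-2,6-dienoate | COC(=O)/C=C(\C)C[C@H](O[Si](C)(C)C(C)(C)C)/C=C(\C)C=O | intermediate
8 | 3-methylbut-3-en-2-one | CC(=O)C(C)=C | starting material
9 | 3-methyl-2-(trimethylsilyloxy)buta-1,3-diene | C=C(C)C(=C)O[Si](C)(C)C | intermediate
10 | methyl (2E,5S,6E,8R)-5-(tert-butyldimethylsilyloxy)-8-hydroxy-3,7,11-trimethyl-10-oxododeca-2,6,11-trienoate | COC(=O)/C=C(\C)C[C@H](O[Si](C)(C)C(C)(C)C)/C=C(\C)[C@H](O)CC(=O)C(C)=C | intermediate
11 | methyl (2E,5S,6E,8R)-5-(tert-butyldimethylsilyloxy)-3,7,11-trimethyl-10-oxo-8-(triethylsilyloxy)dodeca-2,6,11-trienoate | COC(=O)/C=C(\C)C[C@H](O[Si](C)(C)C(C)(C)C)/C=C(\C)[C@H](O[Si](CC)(CC)CC)CC(=O)C(C)=C | intermediate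
12 | (2E,5S,6E,8R)-5-(tert-butyldimethylsilyloxy)-3,7,11-trimethyl-10-oxo-8-(triethylsilyloxy)dodeca-2,6,11-trienoic acid | OC(=O)/C=C(\C)C[C@H](O[Si](C)(C)C(C)(C)C)/C=C(\C)[C@H](O[Si](CC)(CC)CC)CC(=O)C(C)=C | intermediate
13 | acyl chloride of 12 | ClC(=O)/C=C(\C)C[C@H](O[Si](C)(C)C(C)(C)C)/C=C(\C)[C@H](O[Si](CC)(CC)CC)CC(=O)C(C)=C | intermediate
14 | vinylketene: (5S,6E,8R)-5-(tert-butyldimethylsilyloxy)-7,11-dimethyl-3-methylidene-8-(triethylsilyloxy)dodeca-1,6,11-triene-1,10-dione | O=C=CC(=C)C[C@H](O[Si](C)(C)C(C)(C)C)/C=C(\C)[C@H](O[Si](CC)(CC)CC)CC(=O)C(C)=C | intermediate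
15 | (1R,4S,5R,7R)-4-(tert-butyldimethylsilyloxy)-7-methyl-2-methylidene-7-[(1R)-4-methyl-3-oxo-1-(triethylsilyloxy)pent-4-en-1-yl]bicyclo[3.1.1]heptan-6-one | CC[Si](CC)(CC)O[C@H](CC(=O)C(C)=C)[C@@]1(C)[C@H]2C(=O)[C@@H]1C(=C)C[C@@H]2O[Si](C)(C)C(C)(C)C | intermediate
16 | copper enolate of 15 at C6/C7 (phosphine ligands omitted) | CC[Si](CC)(CC)O[C@H](CC(O[Cu])=C(C)C)[C@@]1(C)[C@H]2C(=O)[C@@H]1C(=C)C[C@@H]2O[Si](C)(C)C(C)(C)C | intermediate
17 | (1S,4R,5R,9R,10R,11R)-1-(tert-butyldimethylsilyloxy)-5-hydroxy-9-(triethylsilyloxy)longipin-3(12)-en-7-one | CC[Si](CC)(CC)O[C@@H]1CC(=O)C(C)(C)[C@]2(O)[C@H]3[C@@H](O[Si](C)(C)C(C)(C)C)CC(=C)[C@@H]2[C@]31C | intermediate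
18 | (1S,4R,5R,9R,10R,11R)-1-(tert-butyldimethylsilyloxy)-5-(methoxyoxalyloxy)-9-(triethylsilyloxy)longipin-3(12)-en-7-one | CC[Si](CC)(CC)O[C@@H]1CC(=O)C(C)(C)[C@]2(OC(=O)C(=O)OC)[C@H]3[C@@H](O[Si](C)(C)C(C)(C)C)CC(=C)[C@@H]2[C@]31C | intermediate
19 | (1S,4R,5S,9R,10R,11R)-1-(tert-butyldimethylsilyloxy)-9-(triethylsilyloxy)longipin-3(12)-en-7-one | CC[Si](CC)(CC)O[C@@H]1CC(=O)C(C)(C)[C@@H]2[C@H]3[C@@H](O[Si](C)(C)C(C)(C)C)CC(=C)[C@@H]2[C@]31C | intermediate
20 | (1S,4R,5S,9R,10R,11R)-1-(tert-butyldimethylsilyloxy)-9-hydroxylongipin-3(12)-en-7-one | O[C@@H]1CC(=O)C(C)(C)[C@@H]2[C@H]3[C@@H](O[Si](C)(C)C(C)(C)C)CC(=C)[C@@H]2[C@]31C | intermediate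
21 | (E)-2-methylbut-2-enal | C/C=C(\C)C=O | starting material
22 | (1S,4R,5S,7R,9R,10R,11R)-1-(tert-butyldimethylsilyloxy)-7-hydroxylongipin-3(12)-en-9-yl (E)-2-methylbut-2-enoate | C/C=C(\C)C(=O)O[C@@H]1C[C@@H](O)C(C)(C)[C@@H]2[C@H]3[C@@H](O[Si](C)(C)C(C)(C)C)CC(=C)[C@@H]2[C@]31C | intermediate
23 | 3-methylbut-2-enoic acid | CC(C)=CC(=O)O | starting material
24 | (1S,4R,5S,7R,9R,10R,11R)-1-(tert-butyldimethylsilyloxy)-7-(3-methylbut-2-enoyloxy)longipin-3(12)-en-9-yl (E)-2-methylbut-2-enoate | C/C=C(\C)C(=O)O[C@@H]1C[C@@H](OC(=O)C=C(C)C)C(C)(C)[C@@H]2[C@H]3[C@@H](O[Si](C)(C)C(C)(C)C)CC(=C)[C@@H]2[C@]31C | intermediate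
25 | (1S,4R,5S,7R,9R,10R,11R)-1-hydroxy-7-(3-methylbut-2-enoyloxy)longipin-3(12)-en-9-yl (E)-2-methylbut-2-enoate | C/C=C(\C)C(=O)O[C@@H]1C[C@@H](OC(=O)C=C(C)C)C(C)(C)[C@@H]2[C@H]3[C@@H](O)CC(=C)[C@@H]2[C@]31C | intermediate
26 | (4R,5S,7R,9R,10R,11R)-7-(3-methylbut-2-enoyloxy)-9-[(E)-2-methylbut-2-enoyloxy]longipin-3(12)-en-1-one | C/C=C(\C)C(=O)O[C@@H]1C[C@@H](OC(=O)C=C(C)C)C(C)(C)[C@@H]2[C@H]3C(=O)CC(=C)[C@@H]2[C@]31C | intermediate
27 | (4R,5S,7R,9R,10R,11R)-7-(3-methylbut-2-enoyloxy)-9-[(E)-2-methylbut-2-enoyloxy]longipin-2-en-1-one (CNP0277258.1) | C/C=C(\C)C(=O)O[C@@H]1C[C@@H](OC(=O)C=C(C)C)C(C)(C)[C@@H]2[C@H]3C(=O)C=C(C)[C@@H]2[C@]31C | target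

## Step count and least certain steps

Total: 17 steps, of which steps 1 and 5 prepare the two enol silanes. Longest linear sequence: 16 steps (1 → 2 → 4 → 5 → 7 → 10 → 11 → 12 → 15 → 17 → 18 → 19 → 20 → 22 → 24 → 25 → 27).

**Step 9 (key step).** Most likely failure: slow intramolecular capture of the vinylketene. The alkene carries two allylic silyloxy groups, which lower its nucleophilicity and crowd it, so ketene dimerisation or oligomerisation may win even at high dilution. A second concern is erosion of face selectivity, because the C9 centre sits on the other side of the alkene and may oppose the C1 control (it faces only H-11, so its bias should be the weaker one). Fallback: acid 12 is converted through acyl chloride 13 and pyrrolidine into the N-acylpyrrolidine F1. Tf2O and 2,4,6-trimethylpyridine in 1,2-dichloroethane at reflux generate the much more electrophilic vinylketeniminium ion, whose intramolecular [2+2] cycloaddition (a known keteniminium–alkene reaction type) gives the cyclobutaniminium triflate F2. Aqueous NaHCO3 hydrolysis returns to 15.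

**Step 10.** Most likely failure: the copper hydride reduces the strained cyclobutanone directly, or enolate 16 is protonated before it completes the entropically demanding seven-membered closure; the congested aldolate may also revert by retro-aldol on work-up. Fallback: from 15, RhCl(PPh3)3-catalysed 1,4-hydrosilylation with Et3SiH gives the isolable triethylsilyl enol ether F3. TiCl4 in CH2Cl2 at −78 °C then closes the ring by intramolecular Mukaiyama aldol addition and returns to 17 after aqueous work-up.

**Step 12.** Most likely failure: the tributylstannyl radical adds to the exocyclic C3=C12 alkene. That places a radical on C3 next to the four-membered ring, and ring opening of this cyclobutylcarbinyl radical would destroy the core. Fallback: from 17, 3-(trifluoromethyl)benzoyl chloride and DMAP give the 3-(trifluoromethyl)benzoate F4. Irradiation with 9-methylcarbazole in THF/water cleaves the C5–O bond by photoinduced electron transfer, with no chain-carrying radical that adds to alkenes, and returns to 19.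

**Step 14.** Most likely failure: slow hemiacetal formation between the neopentyl C9 hydroxyl and a conjugated, less electrophilic aldehyde, so that Tishchenko self-condensation of 21 outruns the hydride transfer; acyl migration from O-9 to O-7 is a second risk. Fallback: from 20, Yamaguchi esterification with (E)-2-methylbut-2-enoic acid (2,4,6-trichlorobenzoyl chloride, Et3N, DMAP) gives the keto ester F5. Corey–Bakshi–Shibata reduction ((S)-2-methyl-oxazaborolidine, catecholborane, toluene, −78 °C) then sets C7 by reagent control (large group C6 against small C8) and returns to 22.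

## Further compounds

F1 | step 9 | 1-[(2E,5S,6E,8R)-5-(tert-butyldimethylsilyloxy)-3,7,11-trimethyl-10-oxo-8-(triethylsilyloxy)dodeca-2,6,11-trienoyl]pyrrolidine | O=C(/C=C(\C)C[C@H](O[Si](C)(C)C(C)(C)C)/C=C(\C)[C@H](O[Si](CC)(CC)CC)CC(=O)C(C)=C)N1CCCC1
F2 | step 9 | pyrrolidinium-ylidene (cyclobutaniminium) triflate corresponding to 15 (C5=N+ in place of C5=O) | CC[Si](CC)(CC)O[C@H](CC(=O)C(C)=C)[C@@]1(C)[C@H]2C(=[N+]3CCCC3)[C@@H]1C(=C)C[C@@H]2O[Si](C)(C)C(C)(C)C.[O-]S(=O)(=O)C(F)(F)F
F3 | step 10 | triethylsilyl enol ether of 15 (C7(OSiEt3)=C6(CH3)2) | CC[Si](CC)(CC)O[C@H](CC(O[Si](CC)(CC)CC)=C(C)C)[C@@]1(C)[C@H]2C(=O)[C@@H]1C(=C)C[C@@H]2O[Si](C)(C)C(C)(C)C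
F4 | step 12 | 5-O-[3-(trifluoromethyl)benzoyl] derivative of 17 | CC[Si](CC)(CC)O[C@@H]1CC(=O)C(C)(C)[C@]2(OC(=O)c4cccc(C(F)(F)F)c4)[C@H]3[C@@H](O[Si](C)(C)C(C)(C)C)CC(=C)[C@@H]2[C@]31C
F5 | step 14 | (1S,4R,5S,9R,10R,11R)-1-(tert-butyldimethylsilyloxy)-7-oxolongipin-3(12)-en-9-yl (E)-2-methylbut-2-enoate | C/C=C(\C)C(=O)O[C@@H]1CC(=O)C(C)(C)[C@@H]2[C@H]3[C@@H](O[Si](C)(C)C(C)(C)C)CC(=C)[C@@H]2[C@]31C
A1 | alternative 1 | (2Z,4E,10E)-3,6,6,10-tetramethylcycloundeca-2,4,10-trien-1-one carrying the C7 3-methylbut-2-enoate and C9 (E)-2-methylbut-2-enoate of the target | C/C=C(\C)C(=O)O[C@@H]1C[C@@H](OC(=O)C=C(C)C)C(C)(C)/C=C/C(C)=C\C(=O)/C=C/1C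
A2 | alternative 2 | 7,9-bis(tert-butyldimethylsilyloxy)-3,6,6,10-tetramethyl-5-(p-toluenesulfonyloxy)bicyclo[5.4.0]undec-2-en-1-one (target numbering, C5–C11 bond absent) | CC(C)(C)[Si](C)(C)O[C@@H]1C[C@@H](O[Si](C)(C)C(C)(C)C)C(C)(C)[C@@H](OS(=O)(=O)c2ccc(C)cc2)[C@@H]2C(C)=CC(=O)C[C@@]21C
A3 | alternative 3 | 1,3-dimethyltricyclo[4.1.0.0(2,7)]hept-3-en-5-one (central bond C5–C10 of the target numbering) | CC1=CC(=O)[C@@H]2[C@@H]3[C@H]1[C@]23C
A4 | alternative 3 | (1E)-1-methoxy-4-methyl-3-(trimethylsilyloxy)penta-1,3-diene | CO/C=C/C(O[Si](C)(C)C)=C(C)C
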